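**Plan**

- Retrosynthetic cuts: the 3'-O–benzyl and 8-O–methyl bonds (end game), then C8–C8a of ring A (ring expansion of a squarate-derived cyclobutenone), then C4a–C5 (organomagnesium addition to dimethyl squarate), and last O1–C8a and C2–C3 of ring C (hetero-Diels–Alder of the ring B aldehyde).
- Enabling feature: C5, C6, C7 and C8 of ring A carry four contiguous oxygens with the C5 hydroxyl para to the C8 oxygen. This 2,3-dimethoxyhydroquinone unit maps onto the four carbons of dimethyl squarate, annulated across the C4a=C8a alkene of the 4-pyranone (ring C).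
- Forward order: ring B is purchased; ring C is made as a dihydropyranone, iodinated at its only enol-ether carbon and then dehydrogenated; the cyclobutenone is attached; ring A is closed last.
- Stereochemistry: the target is achiral. The C2 centre of the dihydropyranone, the cyclobutenone carbinol and the transient C8a centre are formed racemic and are all erased.
- The two new ring A hydroxyls differ through the hydrogen bond of 5-OH to the C4 carbonyl, so one methylation and one hydrogenolysis finish the synthesis.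

Key step: step 6

Remark: flavone numbering (ring A C5–C8, ring C O1–C4, ring B primed) is used for ring positions, Ar stands for 3-(benzyloxy)-4,5-dimethoxyphenyl, and the hydroxy aldehyde, Danishefsky's diene and dimethyl squarate are taken to be purchasable. The pyranone is iodinated at the dihydro stage because direct iodination of a 2-aryl-4-pyranone could go to C3, C5 or the arene.

**Step 1**
Reactants: 1 3-hydroxy-4,5-dimethoxybenzaldehyde
Product: 2 3-(benzyloxy)-4,5-dimethoxybenzaldehyde
Conditions: BnBr, K2CO3, DMF, 50 °C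
Reagents that add atoms: benzyl bromide, BrCc1ccccc1
Why: Williamson etherification of the only phenol, chosen because the benzyl ether should survive acid, DDQ, the organomagnesium step, heating and mild base and is removed by hydrogenolysis at the end.

**Step 2**
Reactants: 2 3-(benzyloxy)-4,5-dimethoxybenzaldehyde; 3 Danishefsky's diene, (E)-1-methoxy-3-(trimethylsilyloxy)buta-1,3-diene
Product: 5 rac-2-Ar-2,3-dihydro-4H-pyran-4-one, via silyloxydihydropyran cycloadduct 4 (not isolated)
Conditions: ZnCl2 (20 mol %), THF, rt; then TFA (cat.), CH2Cl2, 0 °C; aq NaHCO3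
Reagents that add atoms: none
Why: Lewis-acid-promoted hetero-Diels–Alder cyclocondensation of an aryl aldehyde with Danishefsky's diene, followed by acid-induced loss of methanol and the silyl group, is a standard entry to 2-aryl-2,3-dihydro-4-pyranones; the C2 centre forms racemic and is removed in step 4.

**Step 3**
Reactants: 5 rac-2-Ar-2,3-dihydro-4H-pyran-4-one
Product: 6 rac-2-Ar-5-iodo-2,3-dihydro-4H-pyran-4-one
Conditions: I2, pyridine, CH2Cl2, 0 °C to rt; aq Na2S2O3
Reagents that add atoms: iodine, II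
Why: α-iodination of a cyclic vinylogous ester with iodine and pyridine should place iodine at C5, the only nucleophilic enol-ether carbon of the dihydropyranone, and unactivated iodine should leave the electron-rich arene alone.

**Step 4**
Reactants: 6 rac-2-Ar-5-iodo-2,3-dihydro-4H-pyran-4-one
Product: 7 2-Ar-5-iodo-4H-pyran-4-one
Conditions: DDQ, 1,4-dioxane, 100 °C
Reagents that add atoms: none
Why: DDQ dehydrogenation of the flavanone-to-flavone type, in which hydride is taken from the benzylic, oxygen-bearing C2–H and the C3 proton is lost, should give the 4-pyranone and leave no enolisable hydrogen for the organometallic step.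

**Step 5**
Reactants: 7 2-Ar-5-iodo-4H-pyran-4-one; 8 dimethyl squarate
Product: 10 rac-4-(6-Ar-4-oxo-4H-pyran-3-yl)-4-hydroxy-2,3-dimethoxycyclobut-2-en-1-one, via pyranonylmagnesium chloride 9 (not isolated)
Conditions: iPrMgCl·LiCl (1.05 equiv), THF, −78 °C; then cannulated into 8 (1.5 equiv), THF, −78 to −40 °C; aq NH4Cl
Reagents that add atoms: none
Why: iodine–magnesium exchange on an α-iodo vinylogous ester (as practised on iodinated uracils, dioxinones and related heterocycles) followed by 1,2-addition to one of the two equivalent squarate carbonyls should give the carbinol, whose racemic centre is lost in step 6.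

**Step 6**
Reactants: 10 rac-4-(6-Ar-4-oxo-4H-pyran-3-yl)-4-hydroxy-2,3-dimethoxycyclobut-2-en-1-one
Product: 13 3'-benzyloxy-5,8-dihydroxy-6,7,4',5'-tetramethoxyflavone, via dienylketene 11 (not isolated), via 8aH-chromenedione 12 (not isolated)
Conditions: degassed p-xylene (0.02 M), 138 °C, argon
Reagents that add atoms: none
Why: Proposed new method: heating should open the cyclobutenone by conrotatory 4π electrocyclic cleavage with the donor hydroxyl turning outward, giving the (Z)-dienylketene 11 in which the pyranone CH next to the ring oxygen (future C8a) lies cis to the ketene; a thermal disrotatory 6π electrocyclisation then joins the ketene carbon to that carbon (C8–C8a), and enolisation of the C8a–H of dienone 12 aromatises ring A to the hydroquinone. The closest known reaction type is the Moore ring expansion of 4-aryl-, 4-heteroaryl- and 4-alkenyl-4-hydroxycyclobutenones to hydroquinones, not yet shown with a 4-oxopyranyl group as the 2π partner. Ring A is the only ring closed, by 6π electrocyclisation of the dienylketene. No stereocentre survives, since the carbinol carbon becomes sp2 on opening and the transient C8a centre of 12 is erased on tautomerisation. The step needs outward rotation of the hydroxyl, which is the electronic preference of a donor group (inward rotation would lead to a butenolide), and closure at a single site, which is fixed because the other neighbour of the attachment carbon is the C4 carbonyl carbon; argon and degassed solvent should keep the hydroquinone from oxidising to the 5,8-quinone.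

**Step 7**
Reactants: 13 3'-benzyloxy-5,8-dihydroxy-6,7,4',5'-tetramethoxyflavone
Product: 14 3'-benzyloxy-5-hydroxy-6,7,8,4',5'-pentamethoxyflavone
Conditions: Me2SO4 (1.05 equiv), K2CO3, degassed acetone, argon, rt to 40 °C
Reagents that add atoms: dimethyl sulfate, COS(=O)(=O)OC
Why: Williamson methylation under weak base should take only the free 8-OH, because the 5-OH is held in a hydrogen bond to the C4 carbonyl and is far less acidic and nucleophilic (the classical partial methylation of 5,8-dihydroxyflavones).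

**Step 8**
Reactants: 14 3'-benzyloxy-5-hydroxy-6,7,8,4',5'-pentamethoxyflavone
Product: 15 Gardenin C
Conditions: H2 (1 atm), 10% Pd/C, EtOAc/MeOH, rt
Reagents that add atoms: none
Why: catalytic hydrogenolysis of the aryl benzyl ether should free the 3'-OH while the flavone C2=C3 bond, the methyl ethers and the chelated phenol stay untouched at one atmosphere and room temperature.

**Compound list**

1 | 3-hydroxy-4,5-dimethoxybenzaldehyde | COc1cc(C=O)cc(O)c1OC | starting material
2 | 3-(benzyloxy)-4,5-dimethoxybenzaldehyde | COc1cc(C=O)cc(OCc2ccccc2)c1OC | intermediate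
3 | Danishefsky's diene, (E)-1-methoxy-3-(trimethylsilyloxy)buta-1,3-diene | CO/C=C/C(=C)O[Si](C)(C)C | starting material
4 | [(6-Ar-2-methoxy-5,6-dihydro-2H-pyran-4-yl)oxy]trimethylsilane (racemic cis/trans mixture, formed in the flask) | COC1C=C(O[Si](C)(C)C)CC(c2cc(OC)c(OC)c(OCc3ccccc3)c2)O1 | intermediate
5 | rac-2-[3-(benzyloxy)-4,5-dimethoxyphenyl]-2,3-dihydro-4H-pyran-4-one | O=C1C=COC(c2cc(OC)c(OC)c(OCc3ccccc3)c2)C1 | intermediate
6 | rac-2-[3-(benzyloxy)-4,5-dimethoxyphenyl]-5-iodo-2,3-dihydro-4H-pyran-4-one | O=C1C(I)=COC(c2cc(OC)c(OC)c(OCc3ccccc3)c2)C1 | intermediate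
7 | 2-[3-(benzyloxy)-4,5-dimethoxyphenyl]-5-iodo-4H-pyran-4-one | O=c1cc(-c2cc(OC)c(OC)c(OCc3ccccc3)c2)occ1I | intermediate
8 | dimethyl squarate (3,4-dimethoxycyclobut-3-ene-1,2-dione) | COC1=C(OC)C(=O)C1=O | starting material
9 | {6-[3-(benzyloxy)-4,5-dimethoxyphenyl]-4-oxo-4H-pyran-3-yl}magnesium chloride, LiCl complex (formed in the flask) | O=c1cc(-c2cc(OC)c(OC)c(OCc3ccccc3)c2)occ1[Mg]Cl.[Li+].[Cl-] | intermediate
10 | rac-4-{6-[3-(benzyloxy)-4,5-dimethoxyphenyl]-4-oxo-4H-pyran-3-yl}-4-hydroxy-2,3-dimethoxycyclobut-2-en-1-one | COC1=C(OC)C(O)(c2coc(-c3cc(OC)c(OC)c(OCc4ccccc4)c3)cc2=O)C1=O | intermediate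
11 | (3Z)-4-{6-[3-(benzyloxy)-4,5-dimethoxyphenyl]-4-oxo-4H-pyran-3-yl}-4-hydroxy-2,3-dimethoxybuta-1,3-dien-1-one (dienylketene, transient) | O=C=C(OC)/C(OC)=C(\c1coc(-c2cc(OC)c(OC)c(OCc3ccccc3)c2)cc1=O)O | intermediate
12 | rac-2-[3-(benzyloxy)-4,5-dimethoxyphenyl]-5-hydroxy-6,7-dimethoxy-8aH-chromene-4,8-dione (transient) | COC1=C(OC)C(=O)C2OC(c3cc(OC)c(OC)c(OCc4ccccc4)c3)=CC(=O)C2=C1O | intermediate
13 | 3'-benzyloxy-5,8-dihydroxy-6,7,4',5'-tetramethoxyflavone | COc1cc(-c2cc(=O)c3c(O)c(OC)c(OC)c(O)c3o2)cc(OCc2ccccc2)c1OC | intermediate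
14 | 3'-benzyloxy-5-hydroxy-6,7,8,4',5'-pentamethoxyflavone | COc1cc(-c2cc(=O)c3c(O)c(OC)c(OC)c(OC)c3o2)cc(OCc2ccccc2)c1OC | intermediate
15 | Gardenin C (5,3'-dihydroxy-6,7,8,4',5'-pentamethoxyflavone) | COc1cc(-c2cc(=O)c3c(O)c(OC)c(OC)c(OC)c3o2)cc(O)c1OC | target

**Totals**

Total step count: 8. Longest linear sequence: 8 steps (1 to 15).

**Steps most likely to fail**

1. Step 6 (bears the label). The ring opening may occur with the hydroxyl turning inward, or the ketene may fail to close onto the electron-poor, polarity-mismatched pyranone carbon; lactonisation or ketene decomposition would then compete, and any hydroquinone formed could oxidise to the quinone. Fallback by known chemistry, setting out from 2 and returning at 13: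
   - Claisen–Schmidt condensation of 2 with the catalogue acetophenone 1-(6-hydroxy-2,3,4-trimethoxyphenyl)ethan-1-one F1 (KOH, EtOH) should give (E)-3-[3-(benzyloxy)-4,5-dimethoxyphenyl]-1-(6-hydroxy-2,3,4-trimethoxyphenyl)prop-2-en-1-one F2.
   - Oxidative cyclisation (I2 cat., DMSO, 130 °C) should give 3'-benzyloxy-5,6,7,4',5'-pentamethoxyflavone F3.
   - Chelation-directed cleavage of the 5-methyl ether (MgI2·OEt2, toluene, 80 °C) should give 3'-benzyloxy-5-hydroxy-6,7,4',5'-tetramethoxyflavone F4.
   - Elbs persulfate oxidation (K2S2O8, aq KOH/pyridine) should give potassium 3'-benzyloxy-5-hydroxy-6,7,4',5'-tetramethoxyflavon-8-yl sulfate F5, which is hydrolysed (aq HCl, Na2SO3, 80 °C) to 13.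

2. Step 5. The magnesiated pyranone may fragment by β-elimination of the ring oxygen, iPrMgCl may add in conjugate fashion to the pyranone, or the reagent may add twice to the squarate. Fallback at the dihydro oxidation level, setting out from 6 and returning at 14:
   - Exchange on 6 (iPrMgCl·LiCl, THF, −78 °C) should give {2-[3-(benzyloxy)-4,5-dimethoxyphenyl]-4-oxo-3,4-dihydro-2H-pyran-5-yl}magnesium chloride, LiCl complex F6, in which only a poor alkoxide leaving group is available for fragmentation.
   - Addition to 8 should give 4-{6-[3-(benzyloxy)-4,5-dimethoxyphenyl]-4-oxo-5,6-dihydro-4H-pyran-3-yl}-4-hydroxy-2,3-dimethoxycyclobut-2-en-1-one F7 (diastereomer mixture).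
   - Thermolysis in p-xylene should pass through (3Z)-4-{6-[3-(benzyloxy)-4,5-dimethoxyphenyl]-4-oxo-5,6-dihydro-4H-pyran-3-yl}-4-hydroxy-2,3-dimethoxybuta-1,3-dien-1-one F8 and 2-[3-(benzyloxy)-4,5-dimethoxyphenyl]-5-hydroxy-6,7-dimethoxy-2,3-dihydro-8aH-chromene-4,8-dione F9 to rac-3'-benzyloxy-5,8-dihydroxy-6,7,4',5'-tetramethoxyflavanone F10.
   - Methylation of the free 8-OH under neutral conditions (TMSCHN2, MeOH/toluene) should give rac-3'-benzyloxy-5-hydroxy-6,7,8,4',5'-pentamethoxyflavanone F11.
   - Dehydrogenation (I2 cat., DMSO, 120 °C) should give 14.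

3. Step 4. Hydride abstraction by DDQ may be sluggish on the iodinated vinylogous ester, or prolonged heating may erode the benzyl ether. Fallback by selenoxide elimination, setting out from 6 and returning at 7:
   - Kinetic deprotonation at C3 (LiN(SiMe3)2, THF, −78 °C) and trapping with PhSeCl should give 2-[3-(benzyloxy)-4,5-dimethoxyphenyl]-5-iodo-3-(phenylselanyl)-2,3-dihydro-4H-pyran-4-one F12 (trans isomer expected to predominate).
   - Oxidation (H2O2, pyridine, CH2Cl2, 0 °C) should give the selenoxide 2-[3-(benzyloxy)-4,5-dimethoxyphenyl]-5-iodo-3-(phenylseleninyl)-2,3-dihydro-4H-pyran-4-one F13, which should undergo syn-elimination across C2–C3 to 7.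

**Further compounds**

F1 | step 6 | 1-(6-hydroxy-2,3,4-trimethoxyphenyl)ethan-1-one | CC(=O)c1c(O)cc(OC)c(OC)c1OC
F2 | step 6 | (E)-3-[3-(benzyloxy)-4,5-dimethoxyphenyl]-1-(6-hydroxy-2,3,4-trimethoxyphenyl)prop-2-en-1-one | COc1cc(/C=C/C(=O)c2c(O)cc(OC)c(OC)c2OC)cc(OCc2ccccc2)c1OC
F3 | step 6 | 3'-benzyloxy-5,6,7,4',5'-pentamethoxyflavone | COc1cc(-c2cc(=O)c3c(OC)c(OC)c(OC)cc3o2)cc(OCc2ccccc2)c1OC
F4 | step 6 | 3'-benzyloxy-5-hydroxy-6,7,4',5'-tetramethoxyflavone | COc1cc(-c2cc(=O)c3c(O)c(OC)c(OC)cc3o2)cc(OCc2ccccc2)c1OC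
F5 | step 6 | potassium 3'-benzyloxy-5-hydroxy-6,7,4',5'-tetramethoxyflavon-8-yl sulfate | COc1cc(-c2cc(=O)c3c(O)c(OC)c(OC)c(OS(=O)(=O)[O-])c3o2)cc(OCc2ccccc2)c1OC.[K+]
F6 | step 5 | {2-[3-(benzyloxy)-4,5-dimethoxyphenyl]-4-oxo-3,4-dihydro-2H-pyran-5-yl}magnesium chloride, LiCl complex | O=C1CC(c2cc(OC)c(OC)c(OCc3ccccc3)c2)OC=C1[Mg]Cl.[Li+].[Cl-]
F7 | step 5 | 4-{6-[3-(benzyloxy)-4,5-dimethoxyphenyl]-4-oxo-5,6-dihydro-4H-pyran-3-yl}-4-hydroxy-2,3-dimethoxycyclobut-2-en-1-one (diastereomer mixture) | COC1=C(OC)C(O)(C2=COC(c3cc(OC)c(OC)c(OCc4ccccc4)c3)CC2=O)C1=O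
F8 | step 5 | (3Z)-4-{6-[3-(benzyloxy)-4,5-dimethoxyphenyl]-4-oxo-5,6-dihydro-4H-pyran-3-yl}-4-hydroxy-2,3-dimethoxybuta-1,3-dien-1-one | O=C=C(OC)/C(OC)=C(\C1=COC(c2cc(OC)c(OC)c(OCc3ccccc3)c2)CC1=O)O
F9 | step 5 | 2-[3-(benzyloxy)-4,5-dimethoxyphenyl]-5-hydroxy-6,7-dimethoxy-2,3-dihydro-8aH-chromene-4,8-dione (diastereomer mixture) | COC1=C(OC)C(=O)C2OC(c3cc(OC)c(OC)c(OCc4ccccc4)c3)CC(=O)C2=C1O
F10 | step 5 | rac-3'-benzyloxy-5,8-dihydroxy-6,7,4',5'-tetramethoxyflavanone | COc1cc(C2CC(=O)c3c(O)c(OC)c(OC)c(O)c3O2)cc(OCc2ccccc2)c1OC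
F11 | step 5 | rac-3'-benzyloxy-5-hydroxy-6,7,8,4',5'-pentamethoxyflavanone | COc1cc(C2CC(=O)c3c(O)c(OC)c(OC)c(OC)c3O2)cc(OCc2ccccc2)c1OC
F12 | step 4 | 2-[3-(benzyloxy)-4,5-dimethoxyphenyl]-5-iodo-3-(phenylselanyl)-2,3-dihydro-4H-pyran-4-one (racemic, diastereomer mixture) | O=C1C(I)=COC(c2cc(OC)c(OC)c(OCc3ccccc3)c2)C1[Se]c1ccccc1
F13 | step 4 | 2-[3-(benzyloxy)-4,5-dimethoxyphenyl]-5-iodo-3-(phenylseleninyl)-2,3-dihydro-4H-pyran-4-one (racemic, diastereomer mixture) | O=C1C(I)=COC(c2cc(OC)c(OC)c(OCc3ccccc3)c2)C1[Se](=O)c1ccccc1
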